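Remark on the chemistry: the C3–C1′ axis between ring C and ring B is taken to rotate freely at room temperature, so the target has no stereochemical element to control.

## Structural features

The target is an isoflavone, in which benzene ring A is fused along C4a–C8a to the pyran-4-one ring C and benzene ring B is attached through C1′ to C3 of ring C. Ring A carries free hydroxyl groups at C5 and C7, the phloroglucinol pattern, with the C5 hydroxyl hydrogen-bonded to the C4 carbonyl; ring B is pentasubstituted, with methoxy groups at C2′, C3′, C4′ and C6′ and one hydrogen at C5′. The molecule has no stereocentre, so no neighbouring stereocentres have to be related, and the C3–C1′ axis, the only conceivable stereo-element, is not expected to be configurationally stable. The fragile parts are the electron-rich phenols of ring A, which are prone to oxidation and C-alkylation, C2 of the chromone, which takes up hydroxide or alkoxide with ring opening, and the four aryl methyl ethers, which must remain while the ring A oxygens are set free. Ring A therefore has to travel as benzyl ethers, and a late demethylation is excluded. The real difficulty is the C3–C1′ bond, because both positions ortho to C1′ are substituted and any late coupling at C3 would work against severe congestion. The key step exploits two features: the chain O1–C2–C3–C4 of ring C, with ring B on C3, has the connectivity of an arylmalonate that has acylated a phenol at oxygen and at the ortho carbon, and ring A corresponds to a symmetrical 3,5-dioxygenated phenol whose two ortho carbons are equivalent, so that closure through O1–C2 and C4–C4a can give only one 3-aryl-4-hydroxycoumarin, which differs from the target skeleton only in the oxidation levels of C2 and C4.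

## Logic of the disconnections

15 ⇒ 14. No skeletal bond is cut; the O5–H and O7–H bonds are exchanged for O–CH2Ph bonds. Free ring A phenols would not survive alkylation, hydride and the thermal step, and the benzyl ether is the one that hydrogenolysis removes beside four methyl ethers. The gain is a set of neutral, non-chelating intermediates. The forward step must cleave two benzyl ethers without reducing the C2=C3 bond.

14 ⇒ 11 (through 13 and 12). No skeletal bond is cut: the C2–H bond and the C4=O group of 14 are traced back to a C2=O lactone and a C4–OCH3 enol ether, so the carbonyl function moves from C4 to C2. This turns the chromone into the coumarin isomer that malonate chemistry can deliver. The gain is a C2–C3–C4 unit oxygenated at both ends. The forward sequence must add exactly one hydride at C2 of 11, ionise 12 at C2 to 13, and hydrolyse 13 at C4.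

11 ⇒ 10. The O4–CH3 bond is cut. The methyl group only tells the two oxygen functions at C2 and C4 apart, so that hydride later attacks C2 alone; without it the vinylogous acid 10 appears. The forward step must alkylate O4 and not the oxygen at C2.

10 ⇒ 2 + 6 (through 9, 8 and 7). The bonds O1–C2 and C4–C4a are cut. Here the bicyclic core falls into a symmetrical phenol and a malonate that already holds ring B on the future C3, so the congested C3–C1′ bond is not formed in the ring-forming step. The gain is the largest of the route: one ring and two skeletal bonds from two monocyclic pieces. The forward step demands that both ester groups of 6 act as acyl donors, that C-acylation occurs at one site only, and that the benzyl ethers of 2 withstand the temperature.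

2 ⇒ 1. Two O–CH2Ph bonds are cut. This leads to the cheapest symmetrical triol. The forward step must stop at the diether and favour O- over C-benzylation.

6 ⇒ 4 + 5. The bond between C1′ and the malonate carbon (the future C3–C1′ bond) is cut. The hindered aryl–carbon bond is thus made by electrophilic substitution with a small, very reactive carbenoid at the only kind of free ring position of 5. The gain is a symmetrical tetraether and a three-carbon unit. The forward step must attack ring carbon and not a methoxy oxygen, and must stop after one substitution.

4 ⇒ 3. The C=N2 bond is cut, which leads to the parent malonic ester. The forward step is a diazo transfer that should use the least hazardous sulfonyl azide.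

## Other disconnections considered

Alternative 1: Cut: ring C is opened at C3–C4 and O1–C8a, and the C5 and C7 oxygens are traced back to fluorine, so that the key step would deliver 5,7-difluoro-3-(2,3,4,6-tetramethoxyphenyl)chromen-4-one A1.
- Forward key step: 2,4,6-trifluorobenzoyl chloride A2 would acylate the enamine 4-[(E)-2-(2,3,4,6-tetramethoxyphenyl)ethenyl]morpholine A3 at its aryl-bearing carbon; this enamine A3 would be made from 2-(2,3,4,6-tetramethoxyphenyl)acetaldehyde A4. Hydrolysis of the enaminone and mild base would let the enol oxygen displace one of the two equivalent ortho fluorides and give A1. Double SNAr on A1 with a benzylic alkoxide would then lead to 14, and hydrogenolysis to 15.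
- In favour: C4 is a carbonyl from the start, so no reduction and hydrolysis are needed; on redox economy the alternative is the better plan. It also avoids 250 °C, so it is the better plan on mildness. The symmetry of A2 makes the closure site unique, which is equal to the chosen plan on regiocontrol.
- Against: the C3–C4 bond is formed at the carbon of A3 that carries the di-ortho-substituted ring B, and A2 is di-ortho-substituted too, so the congested centre is itself the site of coupling. A4 needs formylation of 5 and a one-carbon homologation and is prone to self-condensation, which also burdens the preparation of A3. The two C–O bonds at C5 and C7 of A1 must be made late by an alkoxide, which can also add to C2 of the chromone and open ring C.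
- Comparison: on structure the chosen plan has the ring A oxygens and the C3–C1′ bond in place before ring closure, while the alternative installs the oxygens last on A1. On mechanism the alternative uses polar steps near room temperature against ketene chemistry at 250 °C. On step economy it needs about seven to eight steps, all linear, which is no better than seven steps with a longest line of six.

Alternative 2: Cut: C4a–C4 and C4–C3 at once, which leads back to (E)-3-methoxy-2-(2,3,4,6-tetramethoxyphenyl)-1-[2,4,6-tris(benzyloxy)phenyl]prop-2-en-1-one A5.
- Forward key step: zerovalent palladium, formed from Pd(OAc)2 and a bulky phosphine, would insert into the carbon–iodine bond of 1,3,5-tris(benzyloxy)-2-iodobenzene A6 and take up carbon monoxide A7. The aroylpalladium would add to 1,2,3,5-tetramethoxy-4-[(E)-2-methoxyethenyl]benzene A8 at the aryl-bearing carbon, and β-hydride elimination, followed by equilibration of the push–pull double bond, would give A5. Debenzylation of A5 would free the ortho hydroxyl, which should add to the methoxy-enone and expel the methoxy group to give 15.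
- In favour: it is the most convergent of the four plans, joining both arenes and C4 in one step at the right oxidation level, and only one or two operations follow A5. With A6 and A8 each about two steps from 1 and 5, the longest line would be four to five steps; on convergence and step economy the alternative is the better plan.
- Against: the aroylpalladium from A6 and A7 is flanked by two benzyloxy groups and must add to A8, an electron-rich 1,2-disubstituted alkene, at the carbon bearing a di-ortho-substituted ring. Intermolecular carbonylative Heck reactions of this kind go beyond established practice. Direct Heck arylation without A7, decarbonylation and hydrolysis of the enol ether would compete, and β-hydride elimination has only one hydrogen to use. Debenzylation of A5 must spare the push–pull alkene, and A7 is toxic and needs pressure equipment.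
- Comparison: on structure the alternative makes C4–C3 at the congested carbon between two hindered partners, whereas the chosen key step forms only O1–C2 and C4–C4a. On mechanism it is catalytic and milder in temperature, but rests on an insertion without close analogy, while the chosen condensation belongs to a known thermal reaction class. On step economy the alternative is shorter, and on hazard the two plans are about equal, A7 standing against 4.

Alternative 3: Cut: C4a–C5 and C8–C8a, so that ring A is built last and the key step would deliver 7-hydroxy-5-methoxy-3-(2,3,4,6-tetramethoxyphenyl)chromen-4-one A9.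
- Forward key step: 1,1-dimethoxy-3-(trimethylsilyloxy)buta-1,3-diene A10 would add to the nitro-activated C=C of 3-nitro-5-(2,3,4,6-tetramethoxyphenyl)pyran-4-one A11. The CH2 terminus of A10 would bond to the future C8a and the acetal carbon to the future C4a. Elimination of the nitro group and of one methoxy group would aromatise ring A to A9, and a final demethylation at O5 would give 15.
- In favour: the oxygen pattern of ring A follows from the polarity of A10, which is equal to the chosen plan on regiocontrol. No ring A protecting groups are needed and the C7 hydroxyl of A9 appears free; on protecting-group economy the alternative is the better plan. Conditions are mild and C4 is a carbonyl throughout.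
- Against: A9 carries a methoxy group at C5, so one of five methyl ethers must be cleaved selectively. Chelation-assisted cleavage peri to the carbonyl is plausible, but the C2′ and C6′ methoxy groups also lie near that carbonyl. A11 is not simple: nitration of an aryl pyranone would first strike ring B at C5′, so the nitro group must precede ring B, and the congested C3–C1′ bond still has to be made. The pyranone C=C is a weak dienophile, and A10 may add in conjugate fashion and open the ring.
- Comparison: on structure the alternative postpones the hard bond rather than solving it, whereas the chosen plan makes it first on a simple arene. On mechanism a cycloaddition–elimination cascade is milder than the 250 °C condensation but has more competing pathways. On step economy the multi-step access to A11 and the extra demethylation of A9 make it clearly longer.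

Key step: step 4

## Route

Step 1
Reactants: 1 phloroglucinol
Product: 2 3,5-bis(benzyloxy)phenol
Conditions: BnBr (2.0 equiv), K2CO3, DMF, 0 °C to rt; chromatography
Reagents that add atoms: benzyl bromide, BrCc1ccccc1
Why: Williamson etherification with a weak base in a dipolar aprotic solvent should favour O- over C-benzylation; with two equivalents of halide the diether should be the main member of the statistical series and is separated from the much more polar monoether and the non-polar triether.

Step 2
Reactants: 3 dimethyl malonate
Product: 4 dimethyl 2-diazomalonate
Conditions: 4-AcNHC6H4SO2N3, Et3N, MeCN, 0 °C to rt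
Reagents that add atoms: 4-acetamidobenzenesulfonyl azide, CC(=O)Nc1ccc(cc1)S(=O)(=O)N=[N+]=[N-]
Why: Regitz diazo transfer: the malonate enolate attacks the terminal azide nitrogen and the triazene collapses to the diazo ester and the sulfonamide; this azide is among the least shock-sensitive transfer reagents and its sulfonamide is removed by filtration.

Step 3
Reactants: 4 dimethyl 2-diazomalonate; 5 1,2,3,5-tetramethoxybenzene
Product: 6 dimethyl 2-(2,3,4,6-tetramethoxyphenyl)malonate
Conditions: Rh2(OAc)4 (1 mol %), 5 (2 equiv), ClCH2CH2Cl, 80 °C, slow addition of 4
Reagents that add atoms: none
Why: Rhodium carbenoid aromatic substitution (formal C–H insertion): the electrophilic bis(methoxycarbonyl)carbenoid is attacked by the arene at its only kind of free position (C4 and C6 are equivalent, each ortho to two and para to one methoxy group) and proton transfer restores the aromatic ring. Excess 5 and slow addition should hold back carbene dimerisation and a second substitution.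

Step 4
Reactants: 2 3,5-bis(benzyloxy)phenol; 6 dimethyl 2-(2,3,4,6-tetramethoxyphenyl)malonate
Product: 10 5,7-bis(benzyloxy)-4-hydroxy-3-(2,3,4,6-tetramethoxyphenyl)chromen-2-one, via methoxycarbonyl ketene 7 (not isolated), via mixed aryl methyl malonate 8 (not isolated), via aryloxycarbonyl ketene 9 (not isolated)
Conditions: Ph2O, 250 °C, N2 stream (MeOH distilled off)
Reagents that add atoms: none
Why: At 250 °C 6 should lose methanol to the aryl(methoxycarbonyl)ketene 7, which the hydroxyl of 2 traps to give the mixed ester 8 (bond O1–C2). A second loss of methanol gives the aryloxycarbonyl ketene 9, whose ketene carbon attacks the ring carbon ortho to the ester oxygen (bond C4–C4a), and tautomerisation gives the 4-hydroxycoumarin 10. The closest known reaction type is the thermal cyclocondensation of phenols with substituted malonic esters to 3-substituted 4-hydroxycoumarins. Ring C is closed as a six-membered ring by intramolecular electrophilic aromatic substitution, formally a 6-exo-dig attack of C4a on the ketene carbon with the C=O bond exocyclic, and no stereocentre is formed. The step needs a single site of C-acylation, and the substrate secures it: the two carbons ortho to the hydroxyl of 2 are equivalent, and the ester tether cannot reach the carbon between the two benzyloxy groups. Because C3 of 10 already carries ring B, 10 cannot condense with a second malonate and the congested C3–C1′ bond is never a reacting centre. Removal of methanol drives both eliminations, and benzyl aryl ethers should tolerate a short time at 250 °C under nitrogen, as they do in other diphenyl ether cyclisations.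

Step 5
Reactants: 10 5,7-bis(benzyloxy)-4-hydroxy-3-(2,3,4,6-tetramethoxyphenyl)chromen-2-one
Product: 11 5,7-bis(benzyloxy)-4-methoxy-3-(2,3,4,6-tetramethoxyphenyl)chromen-2-one
Conditions: Me2SO4, K2CO3, acetone, reflux
Reagents that add atoms: dimethyl sulfate, COS(=O)(=O)OC
Why: O-Alkylation of the vinylogous carboxylate of 10 with a hard electrophile should occur mainly at O4 and give the 4-methoxycoumarin; C3 is fully substituted and shielded, so C-methylation is not expected. Any 2-methoxychromone isomer is separable and can be hydrolysed back to 10 with dilute acid.

Step 6
Reactants: 11 5,7-bis(benzyloxy)-4-methoxy-3-(2,3,4,6-tetramethoxyphenyl)chromen-2-one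
Product: 14 5,7-bis(benzyloxy)-3-(2,3,4,6-tetramethoxyphenyl)chromen-4-one, via lactol 12 (not isolated), via 4-methoxychromenylium chloride 13 (not isolated)
Conditions: i-Bu2AlH (1.2 equiv), CH2Cl2, −78 °C; then 2 M aq. HCl, THF, rt
Reagents that add atoms: water, O
Why: Half-reduction of a lactone to a lactol with diisobutylaluminium hydride: the tetrahedral aluminium acetal persists at −78 °C and takes up only one hydride. In aqueous acid lactol 12 ionises at C2 to the aromatic 4-methoxychromenylium ion 13, water adds at C4 and methanol is lost, which leaves the carbonyl at C4 of the stable chromone; this is the hydrolysis of a 4-alkoxybenzopyrylium salt and, overall, a reductive 1,3-carbonyl transposition of a vinylogous ester. Benzyl and aryl methyl ethers are inert to both stages.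

Step 7
Reactants: 14 5,7-bis(benzyloxy)-3-(2,3,4,6-tetramethoxyphenyl)chromen-4-one
Product: 15 5,7-dihydroxy-3-(2,3,4,6-tetramethoxyphenyl)chromen-4-one
Conditions: H2 (1 atm), 10% Pd/C, EtOAc–MeOH, rt
Reagents that add atoms: none
Why: Catalytic hydrogenolysis of two benzyl aryl ethers; aryl methyl ethers are inert, and the trisubstituted C2=C3 bond, shielded by the di-ortho-substituted ring B, should not be reduced at 1 atm if the reaction is stopped at full debenzylation.

## Compound list

1 | phloroglucinol (benzene-1,3,5-triol) | Oc1cc(O)cc(O)c1 | starting material
2 | 3,5-bis(benzyloxy)phenol | Oc1cc(OCc2ccccc2)cc(OCc2ccccc2)c1 | intermediate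
3 | dimethyl malonate | COC(=O)CC(=O)OC | starting material
4 | dimethyl 2-diazomalonate | COC(=O)C(=[N+]=[N-])C(=O)OC | intermediate
5 | 1,2,3,5-tetramethoxybenzene | COc1cc(OC)c(OC)c(OC)c1 | starting material
6 | dimethyl 2-(2,3,4,6-tetramethoxyphenyl)malonate | COC(=O)C(C(=O)OC)c1c(OC)cc(OC)c(OC)c1OC | intermediate
7 | methyl 3-oxo-2-(2,3,4,6-tetramethoxyphenyl)prop-2-enoate (aryl(methoxycarbonyl)ketene; not isolated) | COC(=O)C(=C=O)c1c(OC)cc(OC)c(OC)c1OC | intermediate
8 | 3,5-bis(benzyloxy)phenyl methyl 2-(2,3,4,6-tetramethoxyphenyl)malonate (not isolated) | COC(=O)C(C(=O)Oc1cc(OCc2ccccc2)cc(OCc2ccccc2)c1)c1c(OC)cc(OC)c(OC)c1OC | intermediate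
9 | 3,5-bis(benzyloxy)phenyl 3-oxo-2-(2,3,4,6-tetramethoxyphenyl)prop-2-enoate (aryloxycarbonyl ketene; not isolated) | O=C=C(C(=O)Oc1cc(OCc2ccccc2)cc(OCc2ccccc2)c1)c1c(OC)cc(OC)c(OC)c1OC | intermediate
10 | 5,7-bis(benzyloxy)-4-hydroxy-3-(2,3,4,6-tetramethoxyphenyl)chromen-2-one | COc1cc(OC)c(-c2c(O)c3c(OCc4ccccc4)cc(OCc4ccccc4)cc3oc2=O)c(OC)c1OC | intermediate
11 | 5,7-bis(benzyloxy)-4-methoxy-3-(2,3,4,6-tetramethoxyphenyl)chromen-2-one | COc1cc(OC)c(-c2c(OC)c3c(OCc4ccccc4)cc(OCc4ccccc4)cc3oc2=O)c(OC)c1OC | intermediate
12 | 5,7-bis(benzyloxy)-4-methoxy-3-(2,3,4,6-tetramethoxyphenyl)-2H-chromen-2-ol (racemic lactol; not isolated) | COC1=C(c2c(OC)cc(OC)c(OC)c2OC)C(O)Oc2cc(OCc3ccccc3)cc(OCc3ccccc3)c12 | intermediate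
13 | 5,7-bis(benzyloxy)-4-methoxy-3-(2,3,4,6-tetramethoxyphenyl)chromenylium chloride (not isolated) | COc1c(-c2c(OC)cc(OC)c(OC)c2OC)c[o+]c2cc(OCc3ccccc3)cc(OCc3ccccc3)c12.[Cl-] | intermediate
14 | 5,7-bis(benzyloxy)-3-(2,3,4,6-tetramethoxyphenyl)chromen-4-one | COc1cc(OC)c(-c2coc3cc(OCc4ccccc4)cc(OCc4ccccc4)c3c2=O)c(OC)c1OC | intermediate
15 | 5,7-dihydroxy-3-(2,3,4,6-tetramethoxyphenyl)chromen-4-one | COc1cc(OC)c(-c2coc3cc(O)cc(O)c3c2=O)c(OC)c1OC | target

## Step count and risk

Total: 7 steps. Longest linear sequence: 6 steps (3 → 4 → 6 → 10 → 11 → 14 → 15, steps 2 to 7); the branch from 1 joins at step 4.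

Step 4 (key step). Ketene formation from the hindered dimethyl ester may be slow compared with thermal loss or migration of benzyl groups and with demethoxycarbonylation of 6, and ring closure may stall at the open ester stage. The fallback keeps the same two bonds but changes the acyl donor; it sets out from 6 and returns at 10. Saponification of 6 (LiOH, THF–H2O, then cold acidification) should give 2-(2,3,4,6-tetramethoxyphenyl)malonic acid F1. Esterification with 2,4,6-trichlorophenol and POCl3 below 80 °C should give bis(2,4,6-trichlorophenyl) 2-(2,3,4,6-tetramethoxyphenyl)malonate F2. Heating F2 with 2 in toluene or bromobenzene (110–155 °C) should release the same ketenes by loss of trichlorophenol far below 250 °C and close ring C to 10, the established active-ester variant of this cyclocondensation.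

Step 6. Over-reduction may occur if the aluminium acetal collapses early to the ring-opened enal, or the deactivated and hindered vinylogous carbonate may not be reduced at all. The fallback sets out from 10 and returns at 14. Alkaline hydrolysis of the lactone and decarboxylation of the β-keto acid (aq. NaOH, EtOH, reflux, then acid) should give 1-[2,4-bis(benzyloxy)-6-hydroxyphenyl]-2-(2,3,4,6-tetramethoxyphenyl)ethanone F3. Condensation of F3 with N,N-dimethylformamide dimethyl acetal (toluene, 100 °C, then dilute acid) should close ring C to 14, the classical deoxybenzoin isoflavone synthesis. This path discards C2 and the O1–C2 bond of the key step, which is why it is only a fallback.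

Step 5. Alkylation may go to the wrong oxygen, because O4 is crowded between the C5 benzyloxy group and ring B. The fallback fixes the site by the position of a leaving group and not by an ambident anion; it sets out from 10 and returns at 11. Treatment with POCl3 (BnEt3NCl, MeCN, 80 °C) should give 5,7-bis(benzyloxy)-4-chloro-3-(2,3,4,6-tetramethoxyphenyl)chromen-2-one F4, and NaOMe in MeOH–THF (0 °C to rt) should replace chloride at C4 by addition–elimination.

Step 3. The carbenoid may attack a methoxy oxygen (oxonium ylide and methyl transfer), dimerise, or substitute a second time at the remaining ring C–H. The diazo-free fallback sets out from 5 and returns at 6. Bromination with N-bromosuccinimide (MeCN, 0 °C) at the only kind of free position should give 2-bromo-1,3,4,5-tetramethoxybenzene F5. Palladium-catalysed α-arylation of 3 with F5 [Pd(OAc)2, t-Bu3P·HBF4, K3PO4, toluene, 100 °C] should then give 6; the bulky, electron-rich phosphine is chosen because the bromide is electron-rich and flanked by two methoxy groups.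

Step 1. Selectivity between mono-, di- and tri-O-benzylation may be poor, and C-benzylation of the polyphenoxide may compete. The fallback replaces the statistical alkylation by full protection and one self-limiting deprotection; it sets out from 1 and returns at 2. Acetylation (Ac2O, pyridine) should give benzene-1,3,5-triyl triacetate F6. Benzylation with in situ deacetylation (BnCl, NaH, DMF, slow addition of water), so that no free polyphenoxide accumulates, should give 1,3,5-tris(benzyloxy)benzene F7. EtSNa in DMF at 120 °C should remove one benzyl group by SN2 attack at the benzylic carbon; the phenoxide formed deactivates the remaining ethers towards a second cleavage.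

## Further compounds

F1 | step 4 | 2-(2,3,4,6-tetramethoxyphenyl)malonic acid | COc1cc(OC)c(C(C(=O)O)C(=O)O)c(OC)c1OC
F2 | step 4 | bis(2,4,6-trichlorophenyl) 2-(2,3,4,6-tetramethoxyphenyl)malonate | COc1cc(OC)c(C(C(=O)Oc2c(Cl)cc(Cl)cc2Cl)C(=O)Oc2c(Cl)cc(Cl)cc2Cl)c(OC)c1OC
F3 | step 6 | 1-[2,4-bis(benzyloxy)-6-hydroxyphenyl]-2-(2,3,4,6-tetramethoxyphenyl)ethanone | COc1cc(OC)c(CC(=O)c2c(O)cc(OCc3ccccc3)cc2OCc2ccccc2)c(OC)c1OC
F4 | step 5 | 5,7-bis(benzyloxy)-4-chloro-3-(2,3,4,6-tetramethoxyphenyl)chromen-2-one | COc1cc(OC)c(-c2c(Cl)c3c(OCc4ccccc4)cc(OCc4ccccc4)cc3oc2=O)c(OC)c1OC
F5 | step 3 | 2-bromo-1,3,4,5-tetramethoxybenzene | COc1cc(OC)c(Br)c(OC)c1OC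
F6 | step 1 | benzene-1,3,5-triyl triacetate | CC(=O)Oc1cc(OC(C)=O)cc(OC(C)=O)c1
F7 | step 1 | 1,3,5-tris(benzyloxy)benzene | c1ccc(COc2cc(OCc3ccccc3)cc(OCc3ccccc3)c2)cc1
A1 | alternative 1 | 5,7-difluoro-3-(2,3,4,6-tetramethoxyphenyl)chromen-4-one | COc1cc(OC)c(-c2coc3cc(F)cc(F)c3c2=O)c(OC)c1OC
A2 | alternative 1 | 2,4,6-trifluorobenzoyl chloride | O=C(Cl)c1c(F)cc(F)cc1F
A3 | alternative 1 | 4-[(E)-2-(2,3,4,6-tetramethoxyphenyl)ethenyl]morpholine | COc1cc(OC)c(/C=C/N2CCOCC2)c(OC)c1OC
A4 | alternative 1 | 2-(2,3,4,6-tetramethoxyphenyl)acetaldehyde | COc1cc(OC)c(CC=O)c(OC)c1OC
A5 | alternative 2 | (E)-3-methoxy-2-(2,3,4,6-tetramethoxyphenyl)-1-[2,4,6-tris(benzyloxy)phenyl]prop-2-en-1-one | CO/C=C(\c1c(OC)cc(OC)c(OC)c1OC)C(=O)c1c(OCc2ccccc2)cc(OCc2ccccc2)cc1OCc1ccccc1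
A6 | alternative 2 | 1,3,5-tris(benzyloxy)-2-iodobenzene | Ic1c(OCc2ccccc2)cc(OCc2ccccc2)cc1OCc1ccccc1
A7 | alternative 2 | carbon monoxide | [C-]#[O+]
A8 | alternative 2 | 1,2,3,5-tetramethoxy-4-[(E)-2-methoxyethenyl]benzene | CO/C=C/c1c(OC)cc(OC)c(OC)c1OC
A9 | alternative 3 | 7-hydroxy-5-methoxy-3-(2,3,4,6-tetramethoxyphenyl)chromen-4-one | COc1cc(O)cc2occ(-c3c(OC)cc(OC)c(OC)c3OC)c(=O)c12
A10 | alternative 3 | 1,1-dimethoxy-3-(trimethylsilyloxy)buta-1,3-diene | COC(OC)=CC(=C)O[Si](C)(C)C
A11 | alternative 3 | 3-nitro-5-(2,3,4,6-tetramethoxyphenyl)pyran-4-one | COc1cc(OC)c(-c2cocc([N+](=O)[O-])c2=O)c(OC)c1OC
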